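**Retrosynthetic overview**
- No [4+2] is used. The cyclohexene is the only ring formed, and it is closed late by ring-closing metathesis at C1=C2, after all three stereocentres exist in an open chain.
- Endgame: the aroyl group comes from ArLi addition to the C4 aldehyde followed by oxidation. The formyl group comes from ArBr by Br/Li exchange and DMF. Six MOM ethers come off last.
- Key step: the C3–C4 bond is made by Ir/(P,olefin) plus prolinol-ether amine dual catalysis. This is an enantioconvergent α-allylation of a β-aryl aldehyde with a racemic aryl vinyl carbinol, and it sets C3 and C4 together.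
- C5 is set by Rh/BINAP conjugate arylation of a skipped dienoate made in one cross-metathesis.
- Ring order: three commercial benzene rings are carried through, and the cyclohexene is formed in step 9.

Assumptions:
- Ring numbering is C1(Me)=C2–C3(Ar1, formyl-bearing aryl)–C4(aroyl)–C5(Ar3)–C6.
- The SMILES decodes as 3R,4R,5S, all-trans.
- MOM = CH2OCH3.
- I could not assign the sense of induction of the Ir ligand from memory, so its antipode is defined by the product configuration it must give. Both antipodes are sold.

**Step 1**
Reactants: 1 4-bromoresorcinol; 2 chloromethyl methyl ether (MOMCl)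
Product: 3 1-bromo-2,4-bis(methoxymethoxy)benzene
Conditions: MOMCl (2.5 equiv), iPr2NEt, CH2Cl2, 0 °C → rt
Reagents that add atoms: MOMCl, COCCl
Why: Williamson-type O-alkylation (MOM protection) of both phenols gives ethers that survive the RLi, DIBAL, Rh, Ir and Ru steps and stabilise an ortho-aryllithium.

**Step 2**
Reactants: 3; 4 triisopropyl borate; 5 water (work-up)
Product: 6 [2,4-bis(methoxymethoxy)phenyl]boronic acid
Conditions: n-BuLi, THF, −78 °C; B(OiPr)3, −78 °C → rt; sat. aq NH4Cl
Reagents that add atoms: triisopropyl borate, CC(C)OB(OC(C)C)OC(C)C; water, O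
Why: Br/Li exchange followed by borate trapping works because exchange at −78 °C is much faster than directed ortho-metalation, so boron ends up on the former C–Br carbon.

**Step 3**
Reactants: 7 2-methylpenta-1,4-diene; 8 methyl acrylate
Product: 9 methyl (2E)-5-methylhexa-2,5-dienoate
Conditions: Hoveyda–Grubbs II (2 mol %), 1,4-benzoquinone (10 mol %), CH2Cl2, 40 °C
Reagents that add atoms: methyl acrylate, C=CC(=O)OC
Why: In this olefin cross-metathesis the monosubstituted (type I) alkene couples E-selectively with the acrylate (type II), the 1,1-disubstituted alkene (type III) stays intact, and benzoquinone suppresses Ru–H isomerisation.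

**Step 4**
Reactants: 9; 6 (2 equiv)
Product: 10 methyl (3S)-3-[2,4-bis(methoxymethoxy)phenyl]-5-methylhex-5-enoate
Conditions: [Rh(OH)((R)-BINAP)]2 (2.5 mol %), dioxane/H2O 10:1, 50 °C, no added base
Reagents that add atoms: boronic acid 6, COCOc1ccc(B(O)O)c(OCOC)c1
Why: Hayashi–Miyaura asymmetric 1,4-addition sets C5 as S, since (R)-BINAP gives the mirror of the known (S)-BINAP/E-crotonate → (R)-3-arylbutanoate sense, and the isolated alkene is not an acceptor.

**Step 5**
Reactants: 10
Product: 11 (3S)-3-[2,4-bis(methoxymethoxy)phenyl]-5-methylhex-5-enal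
Conditions: DIBAL-H (1.05 equiv), toluene, −78 °C; Rochelle salt
Reagents that add atoms: none
Why: Partial ester reduction stops at the aldehyde because the aluminium hemiacetal is stable at −78 °C, and the β-stereocentre cannot epimerise.

**Step 6**
Reactants: 12 5-bromo-2,4-dihydroxybenzaldehyde; 2 MOMCl
Product: 13 5-bromo-2,4-bis(methoxymethoxy)benzaldehyde
Conditions: NaH, MOMCl, DMF, 0 °C → rt
Reagents that add atoms: MOMCl, COCCl
Why: MOM protection (O-alkylation) under NaH also alkylates the hydrogen-bonded 2-OH, and the bromide is carried as an acid- and base-stable placeholder for the final formyl group.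

**Step 7**
Reactants: 13; 14 vinylmagnesium bromide
Product: 15 (±)-1-[5-bromo-2,4-bis(methoxymethoxy)phenyl]prop-2-en-1-ol
Conditions: THF, −78 → 0 °C
Reagents that add atoms: vinylmagnesium bromide, C=C[Mg]Br
Why: Grignard 1,2-addition gives a racemic carbinol, which is acceptable because step 8 is enantioconvergent.

**Step 8 (key step)**
Reactants: 11 (1.0 equiv); 15 (1.3 equiv)
Product: 16 (2R,3S)-3-[2,4-bis(methoxymethoxy)phenyl]-2-{(1R)-1-[5-bromo-2,4-bis(methoxymethoxy)phenyl]prop-2-en-1-yl}-5-methylhex-5-enal (ring numbering 3R,4R,5S)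
Conditions: [Ir(cod)Cl]2 (3 mol %), BINOL/dibenzazepine (P,olefin) phosphoramidite (12 mol %, the antipode giving 3R), (S)-α,α-bis[3,5-(CF3)2C6H3]prolinol TMS ether (15 mol %), Zn(OTf)2 (5 mol %), DCE, 25 °C
Reagents that add atoms: carbinol 15 (allyl donor, loses OH), C=CC(O)c1cc(Br)c(OCOC)cc1OCOC
Why: In this stereodivergent Ir-catalysed allylic substitution merged with enamine catalysis, both enantiomers of 15 ionise to one ligand-controlled π-allyl-Ir that is attacked at the branched terminus (C3 = R), the (S)-amine E-enamine exposes one face (C4 = R, the same sense as its nitroalkene Michael additions), and residual ent-11 becomes a separable diastereomer.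

**Step 9**
Reactants: 16
Product: 17 (1R,2R,6S)-2-[5-bromo-2,4-bis(methoxymethoxy)phenyl]-6-[2,4-bis(methoxymethoxy)phenyl]-4-methylcyclohex-3-ene-1-carbaldehyde
Conditions: Grubbs II (5 mol %), CH2Cl2 (0.01 M), 40 °C; then DBU (0.2 equiv), rt
Reagents that add atoms: none
Why: Ring-closing metathesis of the vinyl and isopropenyl groups (loss of ethylene) fixes the trisubstituted alkene at C1=C2 unambiguously, and DBU converges any C4 epimer to the all-equatorial (all-trans) aldehyde.

**Step 10**
Reactants: 17; 3 (1.3 equiv); 18 N,N-dimethylformamide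
Product: 19 5-[(1R,5S,6R)-6-{[2,4-bis(methoxymethoxy)phenyl](hydroxy)methyl}-5-[2,4-bis(methoxymethoxy)phenyl]-3-methylcyclohex-2-en-1-yl]-2,4-bis(methoxymethoxy)benzaldehyde (carbinol epimers, inconsequential)
Conditions: 3, n-BuLi, THF, −78 °C; add 17, −78 °C, 1 h; then n-BuLi (1.5 equiv), −78 °C, 15 min; DMF, −78 → 0 °C; aq NH4Cl
Reagents that add atoms: aryllithium from 3, COCOc1ccc(Br)c(OCOC)c1; DMF, CN(C)C=O
Why: Aryllithium 1,2-addition converts the only carbonyl into an inert lithium alkoxide, after which Br/Li exchange (faster than ortho-metalation at −78 °C) and Bouveault-type formylation turn ArBr into ArCHO without creating or disturbing any ring stereocentre.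

**Step 11**
Reactants: 19
Product: 20 5-[(1R,5S,6R)-6-[2,4-bis(methoxymethoxy)benzoyl]-5-[2,4-bis(methoxymethoxy)phenyl]-3-methylcyclohex-2-en-1-yl]-2,4-bis(methoxymethoxy)benzaldehyde
Conditions: Dess–Martin periodinane, NaHCO3, CH2Cl2, 0 °C → rt
Reagents that add atoms: none
Why: Buffered Dess–Martin oxidation converts both carbinol epimers into one ketone while sparing ArCHO, the alkene and the MOM groups, and C4 is already in its thermodynamic equatorial configuration.

**Step 12**
Reactants: 20
Product: 21 target, 5-[(1R,5S,6R)-6-(2,4-dihydroxybenzoyl)-5-(2,4-dihydroxyphenyl)-3-methylcyclohex-2-en-1-yl]-2,4-dihydroxybenzaldehyde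
Conditions: 3 M aq HCl, MeOH/THF, 35–40 °C, degassed, stopped at full conversion
Reagents that add atoms: none
Why: Acid-catalysed acetal hydrolysis removes all six aryl MOM ethers under conditions mild enough to leave a trisubstituted alkene next to an ortho-phenol uncyclised, and no stereocentre is touched.

**Compound list**
1 | 4-bromoresorcinol | Oc1ccc(Br)c(O)c1 | starting material
2 | chloromethyl methyl ether | COCCl | starting material
3 | 1-bromo-2,4-bis(methoxymethoxy)benzene | COCOc1ccc(Br)c(OCOC)c1 | intermediate
4 | triisopropyl borate | CC(C)OB(OC(C)C)OC(C)C | starting material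
5 | water | O | starting material
6 | [2,4-bis(methoxymethoxy)phenyl]boronic acid | COCOc1ccc(B(O)O)c(OCOC)c1 | intermediate
7 | 2-methylpenta-1,4-diene | C=C(C)CC=C | starting material
8 | methyl acrylate | C=CC(=O)OC | starting material
9 | methyl (2E)-5-methylhexa-2,5-dienoate | C=C(C)C/C=C/C(=O)OC | intermediate
10 | methyl (3S)-3-[2,4-bis(MOMO)phenyl]-5-methylhex-5-enoate | C=C(C)C[C@@H](CC(=O)OC)c1ccc(OCOC)cc1OCOC | intermediate
11 | (3S)-3-[2,4-bis(MOMO)phenyl]-5-methylhex-5-enal | C=C(C)C[C@@H](CC=O)c1ccc(OCOC)cc1OCOC | intermediate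
12 | 5-bromo-2,4-dihydroxybenzaldehyde | O=Cc1cc(Br)c(O)cc1O | starting material
13 | 5-bromo-2,4-bis(methoxymethoxy)benzaldehyde | COCOc1cc(OCOC)c(C=O)cc1Br | intermediate
14 | vinylmagnesium bromide | C=C[Mg]Br | starting material
15 | (±)-1-[5-bromo-2,4-bis(MOMO)phenyl]prop-2-en-1-ol | C=CC(O)c1cc(Br)c(OCOC)cc1OCOC | intermediate
16 | (2R,3S,1′R) acyclic diene aldehyde | C=C[C@@H](c1cc(Br)c(OCOC)cc1OCOC)[C@H](C=O)[C@@H](c1ccc(OCOC)cc1OCOC)CC(C)=C | intermediate
17 | (1R,2R,6S)-cyclohexenecarbaldehyde | CC1=C[C@@H](c2cc(Br)c(OCOC)cc2OCOC)[C@H](C=O)[C@@H](c2ccc(OCOC)cc2OCOC)C1 | intermediate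
18 | N,N-dimethylformamide | CN(C)C=O | starting material
19 | hydroxy aldehyde (carbinol epimers) | CC1=C[C@@H](c2cc(C=O)c(OCOC)cc2OCOC)[C@H](C(O)c2ccc(OCOC)cc2OCOC)[C@@H](c2ccc(OCOC)cc2OCOC)C1 | intermediate
20 | hexa-MOM keto aldehyde | CC1=C[C@@H](c2cc(C=O)c(OCOC)cc2OCOC)[C@H](C(=O)c2ccc(OCOC)cc2OCOC)[C@@H](c2ccc(OCOC)cc2OCOC)C1 | intermediate
21 | CID10073682 | CC1=C[C@@H](c2cc(C=O)c(O)cc2O)[C@H](C(=O)c2ccc(O)cc2O)[C@@H](c2ccc(O)cc2O)C1 | target

**Totals**
- Total steps: 12.
- Longest linear sequence: 9 (steps 1, 2, 4, 5, 8, 9, 10, 11, 12).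

**Three steps most likely to fail, each with one fallback**
1. **Step 8.**
   - Risk: the enamine is hindered by the β-aryl branch, and the carbinol is very electron-rich and ortho-substituted. The likely failure modes are background SN1 reaction, linear product and low conversion.
   - Fallback: make C3–C4 intramolecularly by a chirality-transfer Ireland–Claisen rearrangement. Saponify 10 and esterify the acid with enantioenriched (E)-4-Ar1-but-3-en-2-ol, obtained by CBS reduction of the enone. Rearrange with KHMDS/TMSCl. Convert the resulting acid to the ketone through the Weinreb amide and the aryllithium from 3. Close the ring by RCM of the propenyl/isopropenyl diene.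
2. **Step 4.**
   - Risk: the electron-rich ortho-alkoxy boronic acid may protodeboronate, and 9 may isomerise to the conjugated dienoate.
   - Fallback: create C5 by hydride delivery instead of aryl transfer. Run a Cu-catalysed syn-hydroarylation of methyl 5-methylhex-5-en-2-ynoate with 6 to get the β-aryl enoate. Reduce it by CuH/DTBM-SEGPHOS asymmetric conjugate reduction to give 10.
3. **Step 12.**
   - Risk: acid may cause phenol-to-alkene chroman formation, alkene migration or ketalisation during the six-fold MOM removal.
   - Fallback: change the protecting-group strategy from the start. Use SEM ethers on all three rings, which behave like MOM toward RLi. Remove them together with fluoride (TBAF/DMPU), so the alkene and free phenols never meet Brønsted acid.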